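## Retrosynthetic overview

1. Atom names follow the chromene numbering of the target: pyranone ring O1–C2–C3–C4–C4a–C8a, carbocycle C4a–C5–C6–C7–C8–C8a. The last disconnection cuts the dihydropyranone at C4–C4a and O1–C8a. This gives cis-β-lactone 28 (ring O1–C2–C3–C4, both methyl-bearing centres) and the bromo-methoxy dienone acid 24. In the forward sense the C4a=C8a bond of the carbocycle is inserted into the acyl C4–O1 bond, a 4 → 6 ring expansion.
2. Enabling feature: the pyranone is a vinylogous ester, O1–C8a=C4a–C4=O, and its C4a=C8a edge is shared with the carbocycle. C4a (α) can therefore carry a carbanion (from C–Br) and C8a (β) a leaving group (OMe). O1, C2, C3 and C4 are exactly the four ring atoms of a β-lactone.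
3. Quaternary C8 comes from a Tsuji–Trost para-allylative dearomatisation of the fully substituted phenol 20. A temporary dihydrocoumarin lactone masks the acid and O7, Br blocks C4a, and OMe marks C8a.
4. The lavandulyl chain is attached by Negishi coupling of the zinc reagent from (S)-lavandulyl iodide (made by Evans alkylation). The hexanoic acid centre is set by Cu–H conjugate reduction of the Pechmann coumarin.
5. Ring order: benzene ring (bought) → temporary δ-lactone (closed in step 5, opened in step 14) → β-lactone (step 15) → dihydropyranone (step 16).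

Key step: step 16

Assumption: in steps 7, 13 and 15 the catalyst antipode written is the one expected to give the drawn configuration. If the sense of induction is the opposite, the mirror-image (or pseudo-enantiomeric) catalyst is used.

## Route

Step 1
Reactants: 1 (S)-4-benzyl-1,3-oxazolidin-2-one; 2 3-methylbut-2-enoyl chloride
Product: 4 (S)-4-benzyl-3-(3-methylbut-2-enoyl)-1,3-oxazolidin-2-one, via lithium oxazolidinonide 3 (not isolated)
Conditions: n-BuLi, THF, −78 °C; then 2, −78 → 0 °C
Reagents that add atoms: n-butyllithium, [Li]CCCC (its lithium is present only in 3)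
Why: N-acylation of the lithiated oxazolidinone auxiliary with an acid chloride is standard, and the auxiliary centre is not touched.

Step 2
Reactants: 4 (S)-4-benzyl-3-(3-methylbut-2-enoyl)-1,3-oxazolidin-2-one; 5 1-bromo-3-methylbut-2-ene (prenyl bromide)
Product: 7 (S)-4-benzyl-3-[(2S)-5-methyl-2-(prop-1-en-2-yl)hex-4-enoyl]-1,3-oxazolidin-2-one, via sodium dienolate 6 (not isolated)
Conditions: NaHMDS, THF, −78 °C; then 5, −78 → −40 °C
Reagents that add atoms: sodium hexamethyldisilazide, C[Si](C)(C)[N-][Si](C)(C)C.[Na+] (its sodium is present only in 6)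
Why: This is an Evans alkylation in its deconjugative form, in which the chelated Z-dienolate is alkylated at Cα on the face opposite the benzyl group, setting the (S) centre and moving the alkene out of conjugation to form the isopropenyl group.

Step 3
Reactants: 7 (S)-4-benzyl-3-[(2S)-5-methyl-2-(prop-1-en-2-yl)hex-4-enoyl]-1,3-oxazolidin-2-one
Product: 8 (S)-lavandulol
Conditions: LiBH4, H2O (1.1 equiv), Et2O, 0 °C
Reagents that add atoms: none
Why: Reductive removal of the auxiliary with borohydride is fast at 0 °C, so the β,γ-unsaturated α-centre should neither epimerise nor move into conjugation.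

Step 4
Reactants: 8 (S)-lavandulol
Product: 9 (S)-lavandulyl iodide
Conditions: I2, PPh3, imidazole, CH2Cl2, 0 °C
Reagents that add atoms: iodine, II
Why: Appel-type iodination (Garegg–Samuelsson conditions) substitutes at the primary carbon only, so the neighbouring centre keeps its configuration.

Step 5
Reactants: 10 phloroglucinol; 11 ethyl 3-oxohexanoate
Product: 12 5,7-dihydroxy-4-propyl-2H-chromen-2-one
Conditions: conc. H2SO4, 90 °C
Reagents that add atoms: none
Why: In this Pechmann condensation the threefold symmetry of phloroglucinol allows only one regioisomer, and the lactone formed is the temporary ring of the route.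

Step 6
Reactants: 12 5,7-dihydroxy-4-propyl-2H-chromen-2-one
Product: 13 5-hydroxy-7-methoxy-4-propyl-2H-chromen-2-one
Conditions: MeI (1.05 equiv), K2CO3 (1.1 equiv), acetone, rt
Reagents that add atoms: iodomethane, CI
Why: In this Williamson etherification the 7-OH is the more acidic (conjugated with the pyrone carbonyl) and the less hindered hydroxyl (the 5-OH is peri to the propyl group), so it should react first and mark the future C8a.

Step 7
Reactants: 13 5-hydroxy-7-methoxy-4-propyl-2H-chromen-2-one
Product: 15 (4R)-5-hydroxy-7-methoxy-4-propyl-3,4-dihydro-2H-chromen-2-one, via bis(boryl) ketene acetal 14 (not isolated)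
Conditions: CuCl, NaOt-Bu, (S)-DTBM-SEGPHOS (5 mol % each), HBpin (2.3 equiv), toluene, rt; aq NH4Cl
Reagents that add atoms: pinacolborane, CC1(C)OBOC1(C)C (its boryl groups are present only in 14)
Why: This is a copper hydride-catalysed asymmetric conjugate reduction (1,4-hydroboration) of a 4-substituted coumarin, in which the ligand chooses the face of C4 that receives hydride and so sets the (R) centre.

Step 8
Reactants: 15 (4R)-5-hydroxy-7-methoxy-4-propyl-3,4-dihydro-2H-chromen-2-one
Product: 16 (4R)-6-bromo-5-hydroxy-7-methoxy-4-propyl-3,4-dihydro-2H-chromen-2-one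
Conditions: NBS (1.0 equiv), i-Pr2NH (10 mol %), CH2Cl2, −20 °C
Reagents that add atoms: N-bromosuccinimide, O=C1CCC(=O)N1Br
Why: In the amine-catalysed ortho-bromination of phenols, the N-bromoamine hydrogen-bonded to the OH delivers bromine to the only free ortho carbon, which is the future C4a.

Step 9
Reactants: 16 (4R)-6-bromo-5-hydroxy-7-methoxy-4-propyl-3,4-dihydro-2H-chromen-2-one
Product: 17 (4R)-6-bromo-5-hydroxy-8-iodo-7-methoxy-4-propyl-3,4-dihydro-2H-chromen-2-one
Conditions: NIS (1.05 equiv), TFA (10 mol %), MeCN, 0 °C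
Reagents that add atoms: N-iodosuccinimide, O=C1CCC(=O)N1I
Why: Electrophilic aromatic iodination can only occur at the one remaining ring position, which is para to the free OH and strongly activated.

Step 10
Reactants: 9 (S)-lavandulyl iodide
Product: 18 (S)-lavandulylzinc iodide (THF solution, titrated and used directly)
Conditions: Zn dust (activated), LiCl, THF, 35 °C
Reagents that add atoms: zinc, [Zn]
Why: LiCl-activated zinc inserts directly into the primary C–I bond, and the centre β to the metal is not involved.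

Step 11
Reactants: 17 (4R)-6-bromo-5-hydroxy-8-iodo-7-methoxy-4-propyl-3,4-dihydro-2H-chromen-2-one; 18 (S)-lavandulylzinc iodide
Product: 20 (4R)-6-bromo-5-hydroxy-7-methoxy-8-[(2R)-5-methyl-2-(prop-1-en-2-yl)hex-4-en-1-yl]-4-propyl-3,4-dihydro-2H-chromen-2-one, via sodium phenoxide 19 (not isolated)
Conditions: 17, NaH, THF, 0 °C; then 18 (1.3 equiv), Pd(OAc)2 (3 mol %), SPhos (6 mol %), THF, 40 °C; dil. HCl
Reagents that add atoms: sodium hydride, [Na+].[H-] (its sodium is present only in 19)
Why: In this Negishi sp2–sp3 coupling, oxidative addition at C–I is much faster than at the hindered C–Br, the bulky biaryl phosphine favours reductive elimination over β-hydride elimination, and pre-forming the phenoxide keeps the OH from protonating 18.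

Step 12
Reactants: 21 3-methylbut-2-en-1-ol (prenol)
Product: 22 tert-butyl 3-methylbut-2-en-1-yl carbonate
Conditions: Boc2O, DMAP (5 mol %), CH2Cl2, rt
Reagents that add atoms: di-tert-butyl dicarbonate, CC(C)(C)OC(=O)OC(=O)OC(C)(C)C
Why: O-Acylation of a primary allylic alcohol gives a prenyl donor that releases only the non-nucleophilic base tert-butoxide on ionisation.

Step 13
Reactants: 20 (4R)-6-bromo-5-hydroxy-7-methoxy-8-[(2R)-5-methyl-2-(prop-1-en-2-yl)hex-4-en-1-yl]-4-propyl-3,4-dihydro-2H-chromen-2-one; 22 tert-butyl 3-methylbut-2-en-1-yl carbonate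
Product: 23 (4R,8S)-6-bromo-7-methoxy-8-[(2R)-5-methyl-2-(prop-1-en-2-yl)hex-4-en-1-yl]-8-(3-methylbut-2-en-1-yl)-4-propyl-3,4-dihydro-2H-chromene-2,5(8H)-dione
Conditions: 22 (1.3 equiv), Pd2(dba)3·CHCl3 (2.5 mol %), (R,R)-DACH-phenyl ligand [N,N'-(1R,2R)-cyclohexane-1,2-diylbis(2-diphenylphosphinobenzamide)] (6 mol %), toluene, 0 °C → rt
Reagents that add atoms: none
Why: This is a Tsuji–Trost alkylation run as a para-allylative dearomatisation, known for 4-alkyl-3,5-dialkoxyphenols: both ortho carbons are blocked and O-prenylation is reversible under Pd(0), so the phenoxide attacks the CH2 end of the π-prenyl complex with its para carbon, and the chiral ligand pocket (Br/OMe on one flank, fused lactone on the other) chooses the ring face and sets the quaternary centre.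

Step 14
Reactants: 23 (4R,8S)-6-bromo-7-methoxy-8-[(2R)-5-methyl-2-(prop-1-en-2-yl)hex-4-en-1-yl]-8-(3-methylbut-2-en-1-yl)-4-propyl-3,4-dihydro-2H-chromene-2,5(8H)-dione
Product: 24 (3R)-3-{(5R)-3-bromo-2-hydroxy-4-methoxy-5-[(2R)-5-methyl-2-(prop-1-en-2-yl)hex-4-en-1-yl]-5-(3-methylbut-2-en-1-yl)-6-oxocyclohexa-1,3-dien-1-yl}hexanoic acid
Conditions: LiOH (2.2 equiv), THF–H2O, 0 °C; then 1 M HCl to pH 3
Reagents that add atoms: lithium hydroxide, [Li+].[OH-]
Why: The enol lactone of 23 is a vinylogous anhydride and should be saponified much faster than the methyl vinylogous ester, after which the ring is an anionic β-diketonate and inert to hydroxide, and no stereocentre is touched.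

Step 15
Reactants: 25 propanoyl chloride; 26 acetaldehyde
Product: 28 (3S,4R)-3,4-dimethyloxetan-2-one (cis), via methylketene 27 (not isolated)
Conditions: O-TMS-quinidine (10 mol %), LiClO4, i-Pr2NEt, CH2Cl2–Et2O, −78 °C
Reagents that add atoms: none
Why: In this cinchona-alkaloid-catalysed ketene–aldehyde [2+2] cycloaddition (acyl halide–aldehyde cyclocondensation), the alkaloid binds methylketene as a Z-ammonium enolate that adds to Li+-activated acetaldehyde through a closed transition state, giving the cis lactone and fixing both centres.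

Step 16
Reactants: 24 (3R)-3-{(5R)-3-bromo-2-hydroxy-4-methoxy-5-[(2R)-5-methyl-2-(prop-1-en-2-yl)hex-4-en-1-yl]-5-(3-methylbut-2-en-1-yl)-6-oxocyclohexa-1,3-dien-1-yl}hexanoic acid; 28 (3S,4R)-3,4-dimethyloxetan-2-one
Product: 31 (3R)-3-{(2R,3S,8R)-5-hydroxy-2,3-dimethyl-8-[(2R)-5-methyl-2-(prop-1-en-2-yl)hex-4-en-1-yl]-8-(3-methylbut-2-en-1-yl)-4,7-dioxo-3,4,7,8-tetrahydro-2H-chromen-6-yl}hexanoic acid (target), via trilithio vinyl anion 29 (not isolated), via trilithium keto alkoxide 30 (not isolated)
Conditions: 24, t-BuLi (4.1 equiv), THF, −78 °C; 28 (1.2 equiv), −78 → −20 °C; 1 M HCl, −20 °C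
Reagents that add atoms: tert-butyllithium, [Li]C(C)(C)C (its lithium is present only in 29 and 30)
Why: Proposed new method: t-BuLi first deprotonates the acid and the enol of 24 (masking every ring carbonyl as carboxylate or β-diketonate) and then exchanges the vinylic bromine, so carbanion 29 sits on C4a while C8a still carries methoxide; 29 attacks the strained acyl carbon of 28 with acyl–O cleavage, and the alkoxide freed in 30 adds to C8a of the new β-methoxy enone and expels LiOMe, so the C4a=C8a unit is inserted into the C4–O1 bond and the four-membered ring O1–C2–C3–C4 becomes the six-membered dihydropyranone. The closest known reactions are the opening of β-lactones by organolithium reagents to β-hydroxy ketones, the acylation of α-lithiated vinylogous esters, alkoxide addition–elimination on β-alkoxy enones, and the two-atom ring expansion of β-lactams to 2,3-dihydroquinolin-4-ones by aryne insertion into the N–C(O) bond. The single ring closure is a 6-endo-trig oxa-Michael addition followed by β-elimination of methoxide. No stereocentre is created: C2 and C3 come from 28 with retention because no bond to either carbon is broken, which delivers the less stable cis-2,3-dimethyl array, and C8 and the two side-chain centres are spectators. The step needs acyl attack rather than alkyl C–O attack or α-deprotonation of 28 (favoured by the hard non-stabilised carbanion, the ring strain and −78 °C), and closure at C8a rather than C5 (only C8a bears a leaving group, C5 carries an oxyanion). C3 epimerisation and retro-oxa-Michael opening by LiOMe are limited by staying at or below −20 °C and quenching cold with acid.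

## Compound list

1 | (S)-4-benzyl-1,3-oxazolidin-2-one | O=C1N[C@@H](Cc2ccccc2)CO1 | starting material
2 | 3-methylbut-2-enoyl chloride | CC(C)=CC(=O)Cl | starting material
3 | lithium salt of 1 (not isolated) | O=C1[N-][C@@H](Cc2ccccc2)CO1.[Li+] | intermediate
4 | (S)-4-benzyl-3-(3-methylbut-2-enoyl)-1,3-oxazolidin-2-one | CC(C)=CC(=O)N1[C@@H](Cc2ccccc2)COC1=O | intermediate
5 | 1-bromo-3-methylbut-2-ene (prenyl bromide) | CC(C)=CCBr | starting material
6 | sodium Z-dienolate of 4 (not isolated) | C=C(C)/C=C(\[O-])N1[C@@H](Cc2ccccc2)COC1=O.[Na+] | intermediate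
7 | (S)-4-benzyl-3-[(2S)-5-methyl-2-(prop-1-en-2-yl)hex-4-enoyl]-1,3-oxazolidin-2-one | C=C(C)[C@H](CC=C(C)C)C(=O)N1[C@@H](Cc2ccccc2)COC1=O | intermediate
8 | (S)-lavandulol, (2S)-5-methyl-2-(prop-1-en-2-yl)hex-4-en-1-ol | C=C(C)[C@H](CC=C(C)C)CO | intermediate
9 | (S)-lavandulyl iodide, (3S)-3-(iodomethyl)-2,6-dimethylhepta-1,5-diene | C=C(C)[C@H](CC=C(C)C)CI | intermediate
10 | phloroglucinol (benzene-1,3,5-triol) | Oc1cc(O)cc(O)c1 | starting material
11 | ethyl 3-oxohexanoate | CCCC(=O)CC(=O)OCC | starting material
12 | 5,7-dihydroxy-4-propyl-2H-chromen-2-one | CCCC1=CC(=O)Oc2cc(O)cc(O)c12 | intermediate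
13 | 5-hydroxy-7-methoxy-4-propyl-2H-chromen-2-one | CCCC1=CC(=O)Oc2cc(OC)cc(O)c12 | intermediate
14 | (4R)-7-methoxy-2,5-bis(pinacolboryloxy)-4-propyl-4H-chromene (not isolated) | COc1cc(OB3OC(C)(C)C(C)(C)O3)c2c(c1)OC(OB1OC(C)(C)C(C)(C)O1)=C[C@H]2CCC | intermediate
15 | (4R)-5-hydroxy-7-methoxy-4-propyl-3,4-dihydro-2H-chromen-2-one | COc1cc(O)c2c(c1)OC(=O)C[C@H]2CCC | intermediate
16 | (4R)-6-bromo-5-hydroxy-7-methoxy-4-propyl-3,4-dihydro-2H-chromen-2-one | COc1c(Br)c(O)c2c(c1)OC(=O)C[C@H]2CCC | intermediate
17 | (4R)-6-bromo-5-hydroxy-8-iodo-7-methoxy-4-propyl-3,4-dihydro-2H-chromen-2-one | COc1c(Br)c(O)c2c(c1I)OC(=O)C[C@H]2CCC | intermediate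
18 | [(2S)-5-methyl-2-(prop-1-en-2-yl)hex-4-en-1-yl]zinc iodide | C=C(C)[C@H](CC=C(C)C)C[Zn]I | intermediate
19 | sodium phenoxide of 17 (not isolated) | COc1c(Br)c([O-])c2c(c1I)OC(=O)C[C@H]2CCC.[Na+] | intermediate
20 | (4R)-6-bromo-5-hydroxy-7-methoxy-8-[(2R)-5-methyl-2-(prop-1-en-2-yl)hex-4-en-1-yl]-4-propyl-3,4-dihydro-2H-chromen-2-one | C=C(C)[C@H](CC=C(C)C)Cc1c(OC)c(Br)c(O)c2c1OC(=O)C[C@H]2CCC | intermediate
21 | 3-methylbut-2-en-1-ol (prenol) | CC(C)=CCO | starting material
22 | tert-butyl 3-methylbut-2-en-1-yl carbonate | CC(C)=CCOC(=O)OC(C)(C)C | intermediate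
23 | (4R,8S)-6-bromo-7-methoxy-8-[(2R)-5-methyl-2-(prop-1-en-2-yl)hex-4-en-1-yl]-8-(3-methylbut-2-en-1-yl)-4-propyl-3,4-dihydro-2H-chromene-2,5(8H)-dione | C=C(C)[C@H](CC=C(C)C)C[C@@]1(CC=C(C)C)C2=C([C@H](CCC)CC(=O)O2)C(=O)C(Br)=C1OC | intermediate
24 | (3R)-3-{(5R)-3-bromo-2-hydroxy-4-methoxy-5-[(2R)-5-methyl-2-(prop-1-en-2-yl)hex-4-en-1-yl]-5-(3-methylbut-2-en-1-yl)-6-oxocyclohexa-1,3-dien-1-yl}hexanoic acid | C=C(C)[C@H](CC=C(C)C)C[C@@]1(CC=C(C)C)C(=O)C([C@H](CCC)CC(=O)O)=C(O)C(Br)=C1OC | intermediate
25 | propanoyl chloride | CCC(=O)Cl | starting material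
26 | acetaldehyde | CC=O | starting material
27 | methylketene (not isolated) | CC=C=O | intermediate
28 | (3S,4R)-3,4-dimethyloxetan-2-one (cis) | O1[C@H](C)[C@H](C)C1=O | intermediate
29 | trilithio derivative of 24: carboxylate, enolate and C-lithiated ring carbon in place of C–Br (not isolated) | C=C(C)[C@H](CC=C(C)C)C[C@@]1(CC=C(C)C)C(=O)C([C@H](CCC)CC(=O)[O-])=C([O-])C([Li])=C1OC.[Li+].[Li+] | intermediate
30 | trilithium salt of the (2S,3R)-3-oxido-2-methylbutanoyl dienone, methoxy group still in place (not isolated) | C=C(C)[C@H](CC=C(C)C)C[C@@]1(CC=C(C)C)C(=O)C([C@H](CCC)CC(=O)[O-])=C([O-])C(C(=O)[C@@H](C)[C@@H](C)[O-])=C1OC.[Li+].[Li+].[Li+] | intermediate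
31 | (3R)-3-{(2R,3S,8R)-5-hydroxy-2,3-dimethyl-8-[(2R)-5-methyl-2-(prop-1-en-2-yl)hex-4-en-1-yl]-8-(3-methylbut-2-en-1-yl)-4,7-dioxo-3,4,7,8-tetrahydro-2H-chromen-6-yl}hexanoic acid | C=C(C)[C@H](CC=C(C)C)C[C@@]1(CC=C(C)C)C(=O)C([C@H](CCC)CC(=O)O)=C(O)C2=C1O[C@H](C)[C@H](C)C2=O | target

## Step count and risks

Total step count: 16. Longest linear sequence: 9 steps (5, 6, 7, 8, 9, 11, 13, 14, 16). The lavandulyl branch (1, 2, 3, 4, 10, 11, 13, 14, 16) is equally long.

**Risk 1 (step 16).** The very basic vinyl anion may take the proton at C3 of the lactone instead of attacking the acyl carbon. The lithium aldolate may also undergo retro-aldol cleavage or C3 epimerisation before the ring has closed.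

The fallback uses known reaction types only, sets out from 28 and 24, and returns at 31.
- Lactone 28 is opened with MeNH(OMe)·HCl and i-PrMgCl to (2S,3R)-3-hydroxy-N-methoxy-N,2-dimethylbutanamide F1.
- F1 is silylated (TESCl, imidazole) to (2S,3R)-N-methoxy-N,2-dimethyl-3-(triethylsilyloxy)butanamide F2.
- Anion 29, made from 24 as before, is acylated with F2 in a Weinreb ketone synthesis. The chelated tetrahedral adduct lasts until the quench and no free alkoxide is present. This gives the β-silyloxy ketone (3R)-3-{(5R)-2-hydroxy-4-methoxy-3-[(2S,3R)-2-methyl-3-(triethylsilyloxy)butanoyl]-5-[(2R)-lavandulyl]-5-prenyl-6-oxocyclohexa-1,3-dien-1-yl}hexanoic acid F3.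
- HF·pyridine in THF at 0 °C frees the alcohol, which closes onto the methoxy-bearing ring carbon by addition–elimination with loss of methanol to give 31.

**Risk 2 (step 13).** The ligand may discriminate poorly between the two ring faces at the remote para carbon, or the π-prenyl unit may be captured at oxygen.

The fallback sets out from 20 and returns at 23. Catalyst control is given up. Compound 20 is prenylated with 22 and an achiral catalyst (Pd(PPh3)4, toluene), which should give 23 together with its C8 epimer, the (4R,8R)-dienone lactone F4. The centres at C4 and in the lavandulyl chain are already fixed, so the two products are diastereomers. They are separated by chromatography or crystallisation, and pure 23 is carried on.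

**Risk 3 (step 7).** The peri oxygen substituent may slow hydride delivery to C4 and erode the facial selectivity of the copper hydride.

The fallback sets out from 13 and returns at 15.
- Hydrogenation over Pd/C gives racemic 5-hydroxy-7-methoxy-4-propyl-3,4-dihydro-2H-chromen-2-one F5.
- Aminolysis with (S)-1-phenylethylamine opens the lactone to two diastereomeric amides: (3R)-3-(2,6-dihydroxy-4-methoxyphenyl)-N-[(1S)-1-phenylethyl]hexanamide F6 and its (3S) isomer F7. These are separated by crystallisation.
- Heating F6 with TsOH in toluene re-closes the lactone with loss of the amine. The two phenolic OH groups of F6 are equivalent, so only 15 can form.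

## Further compounds

F1 | step 16 | (2S,3R)-3-hydroxy-N-methoxy-N,2-dimethylbutanamide | CON(C)C(=O)[C@@H](C)[C@@H](C)O
F2 | step 16 | (2S,3R)-N-methoxy-N,2-dimethyl-3-(triethylsilyloxy)butanamide | CON(C)C(=O)[C@@H](C)[C@@H](C)O[Si](CC)(CC)CC
F3 | step 16 | (3R)-3-{(5R)-2-hydroxy-4-methoxy-3-[(2S,3R)-2-methyl-3-(triethylsilyloxy)butanoyl]-5-[(2R)-5-methyl-2-(prop-1-en-2-yl)hex-4-en-1-yl]-5-(3-methylbut-2-en-1-yl)-6-oxocyclohexa-1,3-dien-1-yl}hexanoic acid | C=C(C)[C@H](CC=C(C)C)C[C@@]1(CC=C(C)C)C(=O)C([C@H](CCC)CC(=O)O)=C(O)C(C(=O)[C@@H](C)[C@@H](C)O[Si](CC)(CC)CC)=C1OC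
F4 | step 13 | (4R,8R)-6-bromo-7-methoxy-8-[(2R)-5-methyl-2-(prop-1-en-2-yl)hex-4-en-1-yl]-8-(3-methylbut-2-en-1-yl)-4-propyl-3,4-dihydro-2H-chromene-2,5(8H)-dione | C=C(C)[C@H](CC=C(C)C)C[C@]1(CC=C(C)C)C2=C([C@H](CCC)CC(=O)O2)C(=O)C(Br)=C1OC
F5 | step 7 | racemic 5-hydroxy-7-methoxy-4-propyl-3,4-dihydro-2H-chromen-2-one | COc1cc(O)c2c(c1)OC(=O)CC2CCC
F6 | step 7 | (3R)-3-(2,6-dihydroxy-4-methoxyphenyl)-N-[(1S)-1-phenylethyl]hexanamide | CCC[C@H](CC(=O)N[C@@H](C)c1ccccc1)c1c(O)cc(OC)cc1O
F7 | step 7 | (3S)-3-(2,6-dihydroxy-4-methoxyphenyl)-N-[(1S)-1-phenylethyl]hexanamide | CCC[C@@H](CC(=O)N[C@@H](C)c1ccccc1)c1c(O)cc(OC)cc1O
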